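## The problem

- Target 21 is an unsymmetrical methylene-bridged bis-acylphloroglucinol. Benzene ring A carries the (R)-2-methylbutanoyl group on A1, hydroxyls on A2 and A6, a methyl on A3 and a methoxy on A4. It is joined from A5 through one CH2 to C8 of a 5,7-dihydroxy-2,2,6-trimethylchroman-4-one (ring B benzene, ring C pyranone).
- The only stereocentre is the α-carbon of the aryl ketone side chain. Nothing else in the molecule can control it, so it has to come from the chiral pool and be kept away from enolising acid, Lewis acid or base in every later step.
- Both benzene rings are hexasubstituted, so each substituent must be placed by the way the ring is made or by the single free carbon left on each half.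
- Two oxygen patterns must be set. In ring A only the A4 oxygen, para to the acyl carbon, is methylated. In ring B the two oxygens ortho to C4a differ: the one on C8a is O1 of ring C and neighbours the bridge carbon C8, while the one on C5 stays a hydroxyl next to the C6 methyl.
- Annulating 2-methylphloroglucinol 16 with a five-carbon acyl unit cannot tell these two ortho hydroxyls apart.
- Three things will not survive rough treatment. The diarylmethane link between two phloroglucinol rings redistributes under hot acid or base. Ring C can open by retro-oxa-Michael reaction and reclose on the C5 hydroxyl once that is free. The polyphenols oxidise in basic air.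
- The enabling feature is that ring B can be cut into a four-carbon piece C6–C7–C8–C8a and a two-carbon piece C5–C4a that already carries C4. The oxygens on C7, C8a and C5 then come from three different atoms of two reagents. O5 can arrive as an ether while the C8a oxygen is a free phenol, so ring C can close in one direction only.

## Retrosynthesis

**Bridge.** Target 21 is cut at the A5–CH2 bond into Mannich base 14 and ring A ketone 19; the forward reaction passes through ortho-quinone methide 20.
- Cutting both aryl–CH2 bonds at once (a one-carbon electrophile shared by two phenols) would give statistical mixtures of homo- and heterodimers.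
- Cutting C8–CH2 instead would put the aminomethyl group on the chiral ketone and expose it to one more step.
- Each of 14 and 19 has exactly one free or activated ring carbon, so the union has no regiochemical choice.
- The forward step must run without strong acid or base, so that neither the bridge nor the α-stereocentre is disturbed.

**Ring B/C functional groups.** Mannich base 14 is cut at C8–CH2N back to chromanone 13, and 13 is traced to its C5 ethyl ether 12.
- C8 is the only unsubstituted carbon of 13, so aminomethylation needs no control.
- The C5 ether of 12 sits peri to the C4 carbonyl and is the one ether that a chelating boron trihalide removes under mild conditions.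
- Compound 12 is the point at which the two ortho oxygens are still chemically different.

**Key disconnection.** Chromanone 12 is cut at C5–C6, C4a–C8a and O1–C2 into diene 4 and ynone 9.
- The neighbouring cut at C4–C4a and O1–C2 leads back to 16 and loses the distinction between the ortho hydroxyls.
- In the chosen cut the C7 oxygen is the ketone oxygen of a β-keto ester, the C8a oxygen is its ester carbonyl oxygen, and the C5 oxygen is the ynol ether oxygen of 9.
- Both precursors are acyclic and lie two steps from commercial materials.
- The forward reaction must join the methyl-bearing diene terminus to the ethoxy-bearing alkyne carbon, close the carbocycle through the ketene acetal carbon (cycloadduct 10), aromatise by loss of the C8a methoxy group as the alcohol (aryl enone 11), and let the C8a phenol add to the enone.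

**Diene and ynone.** Diene 4 goes back through lithium dienolate 3 and silyl enol ether 2 to methyl 3-oxopentanoate 1 by two O-silylations. Ynone 9 goes back to carbinol 8, which is cut at the alkynyl–carbinol bond into ethoxyacetylene 5 (as its lithium salt 7) and 3-methylbut-2-enal 6.
- All carbons of ring B and ring C are then present in 1, 5 and 6.
- The only demands are anhydrous handling of 4 and non-acidic handling of 8 and 9.

**Ring A.** Ketone 19 is cut at the A4 O–CH3 bond to triol ketone 18, and 18 at the aryl–acyl bond to (R)-2-methylbutanoic acid 15 (as its chloride 17) and 16.
- Acylating before methylating lets the acyl group differentiate the three hydroxyls: the two ortho ones are chelated and the para one is the most acidic.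
- The two free carbons of 16 are equivalent, so acylation has no regiochemical issue.
- The forward steps must spare the α-stereocentre and stop at mono-O-methylation.

## Roads not taken

**Alternative 1:** ring A is cut at the A1–acyl and A6–O bonds.
- Forward key step: KF with 18-crown-6 releases benzyne A2 from silyl triflate A1. The carboxylate of 15 adds through oxygen to the aryne carbon remote from methoxy. The aryl anion formed next to the methoxy group takes the acyl group, giving ketone A3 with no ring closure. BCl3 would then remove the chelated ortho methyl ether and give 19.
- Merits: no Lewis acid touches the chiral acid, and the oxygen pattern of ring A arrives fully defined. In that respect it is better than step 9 of the chosen plan, which depends on a selective mono-methylation.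
- Weak points: A1 needs a multistep preparation. The acyl shift passes through a strained four-membered intermediate and competes with simple protonation to the aryl ester, more so with an α-branched acyl group. The α-stereocentre sits next to a carbonyl under basic fluoride.
- Comparison: this road addresses only ring A. The regiochemistry of ring B and the bridge are left unsolved. The chosen plan reaches 19 in two steps from commercial materials and spends its new chemistry on ring B, where classical methods fail.

**Alternative 2:** ring A is cut at A1–A6 and A2–A3 and built by benzannulation on a bridge that is already in place.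
- Forward key step: heating racemic cyclobutenone A4 with siloxyalkyne A5 opens the four-membered ring to a vinylketene, which adds the alkyne; a second ring opening and a six-electron closure give phenol A6.
- Merits: the methylene bridge is an ordinary C–C bond made early, so it cannot redistribute. The three oxygens of ring A emerge differentiated as methoxy, silyloxy and hydroxyl. On the bridge it is safer than step 10 of the chosen plan.
- Weak points: A4 requires a regiodefined chromanone electrophile, so the ring B problem is only moved. A6 still lacks the chiral acyl group, which would have to be introduced late at a hindered carbon of a large molecule with the same risk to the stereocentre. Two benzyl groups and one silyl group remain to be removed.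
- Comparison: the sequence is much longer and linear. The chosen plan instead gives each half a single free carbon, so the bridge step has no regiochemical choice, and it keeps the longest linear sequence at six steps.

**Alternative 3:** the chromanone is cut at C4–C4a and O1–C2.
- Forward key step: symmetric phenol A7 is esterified to A8. Bi(OTf)3 promotes Fries rearrangement, and the liberated phenol adds to the enone to give dimethoxychromanone A9.
- Merits: the two ortho positions of A7 are identical, so the regiochemistry of A9 is unambiguous. The reaction type is well known. Up to A9 this road is better precedented than step 5 of the chosen plan.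
- Weak points: both methyl ethers must be cleaved before the bridge is made, because the A4 methyl ether of the target must stay. The C7 ether is not chelated and needs BBr3 or a comparably strong reagent. Under those conditions ring C can open and, once O5 is free, reclose on either hydroxyl, which gives back the ambiguity that symmetry had removed. A7 is also a costlier starting material than 1, 5 and 6.
- Comparison: the chosen plan delivers the C7 hydroxyl free and O5 as a chelated ether that BCl3 removes at low temperature. It pays for this with an unprecedented key step.

Key step: step 5

Assumption: (R)-2-methylbutanoic acid 15 is taken as purchasable in high enantiomeric purity; the C2=C3 geometry of 2 and the ketene acetal geometry of 4 are of no consequence, since both are erased later.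

## Route

Step 1
Reactants: 1 methyl 3-oxopentanoate
Product: 2 methyl 3-(trimethylsilyloxy)pent-2-enoate
Conditions: TMSCl, Et3N, PhMe, 23 °C
Reagents that add atoms: chlorotrimethylsilane, C[Si](C)(C)Cl
Why: Silyl enol ether formation: Et3N is basic enough for the doubly activated methylene of the β-keto ester, and the enol oxygen is silylated while the ester is untouched.

Step 2
Reactants: 2 methyl 3-(trimethylsilyloxy)pent-2-enoate
Product: 4 (3Z)-1-methoxy-1,3-bis(trimethylsilyloxy)penta-1,3-diene, via lithium dienolate 3 (not isolated)
Conditions: LiN(i-Pr)2, THF, −78 °C; then TMSCl, −78 to 23 °C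
Reagents that add atoms: chlorotrimethylsilane, C[Si](C)(C)Cl
Why: γ-Deprotonation of the vinylogous ester gives the extended ester enolate 3, which is silylated on oxygen; this is the standard preparation of 1-alkoxy-1,3-bis(silyloxy)dienes from β-keto esters, and the methyl group should settle trans to the diene chain.

Step 3
Reactants: 5 ethoxyacetylene; 6 3-methylbut-2-enal
Product: 8 rac-1-ethoxy-5-methylhex-4-en-1-yn-3-ol, via lithium ethoxyacetylide 7 (not isolated)
Conditions: n-BuLi, THF, −78 °C; then 6, −78 to 0 °C; H2O
Reagents that add atoms: none
Why: Acetylide addition to an aldehyde: the hard lithium alkynide adds 1,2 to the enal at low temperature; the carbinol centre is racemic and is destroyed in step 4.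

Step 4
Reactants: 8 rac-1-ethoxy-5-methylhex-4-en-1-yn-3-ol
Product: 9 1-ethoxy-5-methylhex-4-en-1-yn-3-one
Conditions: MnO2, CH2Cl2, 23 °C
Reagents that add atoms: none
Why: MnO2 oxidation of an alcohol that is both allylic and propargylic; the neutral heterogeneous oxidant avoids the acid-induced Meyer–Schuster rearrangement of the ethoxyalkynyl carbinol.

Step 5
Reactants: 4 (3Z)-1-methoxy-1,3-bis(trimethylsilyloxy)penta-1,3-diene; 9 1-ethoxy-5-methylhex-4-en-1-yn-3-one
Product: 12 5-ethoxy-7-hydroxy-2,2,6-trimethylchroman-4-one, via cyclohexadiene cycloadduct 10 (not isolated), via open aryl enone 11 (not isolated)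
Conditions: PhMe, 23 to 60 °C; then K2CO3 (20 mol%), MeOH, 23 to 50 °C
Reagents that add atoms: none
Why: Proposed new method: the closest known reaction type is the Diels–Alder reaction of 1-alkoxy-1,3-bis(silyloxy)buta-1,3-dienes with acetylenic ketones and esters, which aromatises to resorcinols by loss of the alcohol; new here are the ethoxy group on the alkyne and the ring closure that follows in the same flask. The methyl-bearing terminus of 4, its most nucleophilic carbon, should bond to the ethoxy-bearing alkyne carbon of 9 (β to the ketone) and the ketene acetal carbon to the α-carbon, in an asynchronous [4+2] cycloaddition or, equivalently, a conjugate addition followed by a Claisen-type 6-exo-trig closure, giving 10 with C5–C6 and C4a–C8a formed and ring B closed. Catalytic K2CO3 in methanol should then remove both silyl groups, the C8a hemiketal loses methanol and the C6 hydrogen shifts, so that aromatisation to 11 drives the sequence. In 11 the C8a phenoxide adds to the dimethyl-substituted enone carbon in a 6-endo-trig oxa-Michael closure (the known cyclisation of 2-hydroxyaryl 2-methylprop-1-enyl ketones), forming O1–C2 and ring C. No stereocentre survives, since the two sp3 centres of 10 are erased on aromatisation. Regiochemistry rests on the match of the nucleophilic diene terminus with the sp-hybridised, unhindered alkyne β-carbon, whereas the competing enone β-carbon is disubstituted; the [4+2] mode is favoured over a [3+3] closure through C2 of the diene onto the ketone by leaving out any Lewis acid. The direction of ring C closure is not a matter of selectivity, because O5 is an ethyl ether and the C7 hydroxyl is para to C4a.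

Step 6
Reactants: 12 5-ethoxy-7-hydroxy-2,2,6-trimethylchroman-4-one
Product: 13 5,7-dihydroxy-2,2,6-trimethylchroman-4-one
Conditions: BCl3, CH2Cl2, −78 to 0 °C; then H2O
Reagents that add atoms: none
Why: Chelation-controlled cleavage of an aryl ether peri to a carbonyl: BCl3 bridges the C4 carbonyl and O5 in a six-membered chelate and chloride removes the ethyl group; the unchelated tertiary O1–C2 ether should survive at low temperature and the C7 borate is hydrolysed on work-up.

Step 7
Reactants: 13 5,7-dihydroxy-2,2,6-trimethylchroman-4-one
Product: 14 8-[(dimethylamino)methyl]-5,7-dihydroxy-2,2,6-trimethylchroman-4-one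
Conditions: CH2=NMe2+ I−, Et3N, CH2Cl2, 23 °C
Reagents that add atoms: dimethylmethyleneiminium iodide, C=[N+](C)C.[I-]
Why: Mannich aminomethylation with a preformed iminium salt; C8 is the only unsubstituted ring carbon and is activated by the ortho C7 hydroxyl and by O1.

Step 8
Reactants: 15 (R)-2-methylbutanoic acid; 16 2-methylbenzene-1,3,5-triol (2-methylphloroglucinol)
Product: 18 (R)-2-methyl-1-(2,4,6-trihydroxy-3-methylphenyl)butan-1-one, via (R)-2-methylbutanoyl chloride 17 (not isolated)
Conditions: (COCl)2, DMF (cat.), CH2Cl2, 0 to 23 °C; then 16, AlCl3, PhNO2–CH2Cl2, 0 to 23 °C
Reagents that add atoms: none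
Why: Acid chloride formation without amine base (no ketene pathway) followed by Friedel–Crafts C-acylation of the phloroglucinol; the two free carbons of 16 are equivalent and the first acyl group deactivates the ring, and the α-stereocentre comes from 15 and should be kept by the low temperature.

Step 9
Reactants: 18 (R)-2-methyl-1-(2,4,6-trihydroxy-3-methylphenyl)butan-1-one
Product: 19 (R)-1-(2,6-dihydroxy-4-methoxy-3-methylphenyl)-2-methylbutan-1-one
Conditions: Me2SO4 (1 equiv), K2CO3 (1 equiv), acetone, 0 to 23 °C
Reagents that add atoms: dimethyl sulfate, COS(=O)(=O)OC
Why: Williamson O-methylation of the most acidic phenol: the C4 hydroxyl is para to the carbonyl and not hydrogen-bonded, whereas the C2 and C6 hydroxyls are held in chelation with the ketone; one equivalent of the hard electrophile favours O- over C-methylation.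

Step 10
Reactants: 14 8-[(dimethylamino)methyl]-5,7-dihydroxy-2,2,6-trimethylchroman-4-one; 19 (R)-1-(2,6-dihydroxy-4-methoxy-3-methylphenyl)-2-methylbutan-1-one
Product: 21 8-{[2,4-dihydroxy-6-methoxy-5-methyl-3-((R)-2-methylbutanoyl)phenyl]methyl}-5,7-dihydroxy-2,2,6-trimethylchroman-4-one, via ortho-quinone methide 20 (not isolated)
Conditions: 1,4-dioxane, 90 °C, slow Ar stream
Reagents that add atoms: none
Why: Thermal loss of dimethylamine from the phenolic Mannich base gives ortho-quinone methide 20, which alkylates 19 at its only free ring carbon in a Friedel–Crafts-type conjugate addition followed by rearomatisation, the known route to unsymmetrical methylene-bridged bis-acylphloroglucinols; no stereocentre is formed, and the phenols buffer the amine so that the α-carbon of the ketone should not enolise.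

## Compound list

1 | methyl 3-oxopentanoate | CCC(=O)CC(=O)OC | starting material
2 | methyl 3-(trimethylsilyloxy)pent-2-enoate (mixture of double-bond isomers) | CCC(O[Si](C)(C)C)=CC(=O)OC | intermediate
3 | lithium 1-methoxy-3-(trimethylsilyloxy)penta-1,3-dien-1-olate (not isolated) | C/C=C(\O[Si](C)(C)C)C=C(OC)[O-].[Li+] | intermediate
4 | (3Z)-1-methoxy-1,3-bis(trimethylsilyloxy)penta-1,3-diene (ketene acetal geometry unassigned) | C/C=C(\O[Si](C)(C)C)C=C(OC)O[Si](C)(C)C | intermediate
5 | ethoxyacetylene | CCOC#C | starting material
6 | 3-methylbut-2-enal | CC(C)=CC=O | starting material
7 | lithium ethoxyacetylide, LiC≡COEt (not isolated) | CCOC#C[Li] | intermediate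
8 | rac-1-ethoxy-5-methylhex-4-en-1-yn-3-ol | CCOC#CC(O)C=C(C)C | intermediate
9 | 1-ethoxy-5-methylhex-4-en-1-yn-3-one | CCOC#CC(=O)C=C(C)C | intermediate
10 | 1-[2-ethoxy-6-methoxy-3-methyl-4,6-bis(trimethylsilyloxy)cyclohexa-1,4-dien-1-yl]-3-methylbut-2-en-1-one (diastereomer mixture, not isolated) | CCOC1=C(C(=O)C=C(C)C)C(OC)(O[Si](C)(C)C)C=C(O[Si](C)(C)C)C1C | intermediate
11 | 1-(2-ethoxy-4,6-dihydroxy-3-methylphenyl)-3-methylbut-2-en-1-one (not isolated) | CCOc1c(C)c(O)cc(O)c1C(=O)C=C(C)C | intermediate
12 | 5-ethoxy-7-hydroxy-2,2,6-trimethylchroman-4-one | CCOc1c(C)c(O)cc2OC(C)(C)CC(=O)c12 | intermediate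
13 | 5,7-dihydroxy-2,2,6-trimethylchroman-4-one | Cc1c(O)cc2OC(C)(C)CC(=O)c2c1O | intermediate
14 | 8-[(dimethylamino)methyl]-5,7-dihydroxy-2,2,6-trimethylchroman-4-one | Cc1c(O)c(CN(C)C)c2OC(C)(C)CC(=O)c2c1O | intermediate
15 | (R)-2-methylbutanoic acid | CC[C@@H](C)C(=O)O | starting material
16 | 2-methylbenzene-1,3,5-triol (2-methylphloroglucinol) | Cc1c(O)cc(O)cc1O | starting material
17 | (R)-2-methylbutanoyl chloride (not isolated) | CC[C@@H](C)C(=O)Cl | intermediate
18 | (R)-2-methyl-1-(2,4,6-trihydroxy-3-methylphenyl)butan-1-one | CC[C@@H](C)C(=O)c1c(O)c(C)c(O)cc1O | intermediate
19 | (R)-1-(2,6-dihydroxy-4-methoxy-3-methylphenyl)-2-methylbutan-1-one | CC[C@@H](C)C(=O)c1c(O)c(C)c(OC)cc1O | intermediate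
20 | 5-hydroxy-2,2,6-trimethyl-8-methylidene-2,3-dihydro-4H-chromene-4,7(8H)-dione (not isolated) | C=C1C(=O)C(C)=C(O)C2=C1OC(C)(C)CC2=O | intermediate
21 | 8-{[2,4-dihydroxy-6-methoxy-5-methyl-3-((R)-2-methylbutanoyl)phenyl]methyl}-5,7-dihydroxy-2,2,6-trimethylchroman-4-one | CC[C@@H](C)C(=O)c1c(O)c(C)c(OC)c(Cc2c(O)c(C)c(O)c3c2OC(C)(C)CC3=O)c1O | target

## Step count and risks

Total: 10 steps. Longest linear sequence: 6 steps (steps 1, 2, 5, 6, 7, 10; the ynone branch, steps 3, 4, 5, 6, 7, 10, is equally long).

**Step 5 (key step, proposed new method).**
- Risk: the ethoxy group donates into the ynone, so the cycloaddition may be slow. Heating much further invites retro-ene loss of ethylene from the ethoxyalkyne and protodesilylation of the diene. The diene may instead close through its C2 onto the ketone in a [3+3] sense, which would give a salicylate and not a resorcinol.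
- Fallback (known chemistry): the fallback sets out from 16. It is heated with 3-methylbut-2-enoic acid in P2O5/MeSO3H at 70 °C (Friedel–Crafts acylation and oxa-Michael closure in one flask). This should give 13 together with its regioisomer 5,7-dihydroxy-2,2,8-trimethylchroman-4-one F1, which is separated by chromatography. The route is rejoined at 13 and step 6 is not needed. The price is the loss of regiocontrol.

**Step 8.**
- Risk: enolisation of the aluminium-complexed ketone, or of the acid chloride, would erode the enantiomeric purity. O-acylation or double acylation would lower the return.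
- Fallback: the fallback sets out from 16. It is converted with chloromethyl methyl ether and i-Pr2NEt into 1,3,5-tris(methoxymethoxy)-2-methylbenzene F2. n-BuLi in THF at 0 °C lithiates a ring carbon between two methoxymethoxy groups. The aryllithium is acylated with (R)-N-methoxy-N,2-dimethylbutanamide F3, made from 15 with 1,1'-carbonyldiimidazole and N,O-dimethylhydroxylamine hydrochloride. This gives (R)-2-methyl-1-[2,4,6-tris(methoxymethoxy)-3-methylphenyl]butan-1-one F4. Dilute HCl in methanol removes the acetals and the route is rejoined at 18. No Lewis acid meets the stereocentre.

**Step 9.**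
- Risk: methylation may run on to a dimethyl ether or take place at the less hindered ortho hydroxyl, and the phenoxide may be methylated on its free ring carbon.
- Fallback: the oxygen methyl is bought in and the carbon methyl is added last. The fallback sets out from 15 (through F3) and from purchased 5-methoxybenzene-1,3-diol F5. Bis-protection gives 1-methoxy-3,5-bis(methoxymethoxy)benzene F6. Lithiation with n-BuLi between the two methoxymethoxy groups and acylation with F3 give (R)-1-[4-methoxy-2,6-bis(methoxymethoxy)phenyl]-2-methylbutan-1-one F7. HCl in methanol gives the symmetric (R)-1-(2,6-dihydroxy-4-methoxyphenyl)-2-methylbutan-1-one F8. Its two free ring carbons are equivalent, and C-methylation with one equivalent of MeI and NaOMe in methanol at 0 °C rejoins the route at 19.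

**Step 10.**
- Risk: amine loss from 14 may need temperatures at which the methylene bridge redistributes into symmetrical dimers, ring C opens by retro-oxa-Michael reaction, or dimethylamine epimerises the α-carbon.
- Fallback: the fallback sets out from 14. It is quaternised with MeI in acetone to [(5,7-dihydroxy-2,2,6-trimethyl-4-oxochroman-8-yl)methyl]trimethylammonium iodide F9. With NaHCO3 in aqueous acetonitrile at 23 °C this salt should release 20 in the presence of 19, and the route is rejoined at 21 without heating.

**Step 4 (with the handling of 8).**
- Risk: the ethoxyalkynyl carbinol may rearrange to the dienoic ester on silica or on acidic batches of MnO2, and the ynol ether may be hydrated.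
- Fallback: the fallback sets out from 5, lithiated to 7 as in step 3. The acetylide is added at −78 °C to N-methoxy-N,3-dimethylbut-2-enamide F10, made from 3-methylbut-2-enoyl chloride and N,O-dimethylhydroxylamine hydrochloride with pyridine. A buffered quench should give 9 directly, so the carbinol 8 and the oxidation are bypassed.

## Further compounds

F1 | step 5 | 5,7-dihydroxy-2,2,8-trimethylchroman-4-one | Cc1c(O)cc(O)c2C(=O)CC(C)(C)Oc12
F2 | step 8 | 1,3,5-tris(methoxymethoxy)-2-methylbenzene | Cc1c(OCOC)cc(OCOC)cc1OCOC
F3 | step 8 | (R)-N-methoxy-N,2-dimethylbutanamide | CC[C@@H](C)C(=O)N(C)OC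
F4 | step 8 | (R)-2-methyl-1-[2,4,6-tris(methoxymethoxy)-3-methylphenyl]butan-1-one | CC[C@@H](C)C(=O)c1c(OCOC)c(C)c(OCOC)cc1OCOC
F5 | step 9 | 5-methoxybenzene-1,3-diol (purchased) | COc1cc(O)cc(O)c1
F6 | step 9 | 1-methoxy-3,5-bis(methoxymethoxy)benzene | COCOc1cc(OC)cc(OCOC)c1
F7 | step 9 | (R)-1-[4-methoxy-2,6-bis(methoxymethoxy)phenyl]-2-methylbutan-1-one | CC[C@@H](C)C(=O)c1c(OCOC)cc(OC)cc1OCOC
F8 | step 9 | (R)-1-(2,6-dihydroxy-4-methoxyphenyl)-2-methylbutan-1-one | CC[C@@H](C)C(=O)c1c(O)cc(OC)cc1O
F9 | step 10 | [(5,7-dihydroxy-2,2,6-trimethyl-4-oxochroman-8-yl)methyl]trimethylammonium iodide | Cc1c(O)c(C[N+](C)(C)C)c2OC(C)(C)CC(=O)c2c1O.[I-]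
F10 | step 4 | N-methoxy-N,3-dimethylbut-2-enamide | CC(C)=CC(=O)N(C)OC
A1 | alternative 1 | 3,5-dimethoxy-4-methyl-2-(trimethylsilyl)phenyl trifluoromethanesulfonate | COc1cc(OS(=O)(=O)C(F)(F)F)c([Si](C)(C)C)c(OC)c1C
A2 | alternative 1 | 3,5-dimethoxy-4-methylbenzyne | COC1=CC#CC(OC)=C1C
A3 | alternative 1 | (R)-1-(6-hydroxy-2,4-dimethoxy-3-methylphenyl)-2-methylbutan-1-one | CC[C@@H](C)C(=O)c1c(OC)c(C)c(OC)cc1O
A4 | alternative 2 | rac-4-{[5,7-bis(benzyloxy)-2,2,6-trimethyl-4-oxochroman-8-yl]methyl}-3-methoxy-2-methylcyclobut-2-en-1-one | COC1=C(C)C(=O)C1Cc1c(OCc2ccccc2)c(C)c(OCc2ccccc2)c2c1OC(C)(C)CC2=O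
A5 | alternative 2 | (triisopropylsilyloxy)acetylene | C#CO[Si](C(C)C)(C(C)C)C(C)C
A6 | alternative 2 | 5,7-bis(benzyloxy)-8-{[6-hydroxy-2-methoxy-3-methyl-4-(triisopropylsilyloxy)phenyl]methyl}-2,2,6-trimethylchroman-4-one | COc1c(C)c(O[Si](C(C)C)(C(C)C)C(C)C)cc(O)c1Cc1c(OCc2ccccc2)c(C)c(OCc2ccccc2)c2c1OC(C)(C)CC2=O
A7 | alternative 3 | 3,5-dimethoxy-4-methylphenol | COc1cc(O)cc(OC)c1C
A8 | alternative 3 | 3,5-dimethoxy-4-methylphenyl 3-methylbut-2-enoate | COc1cc(OC(=O)C=C(C)C)cc(OC)c1C
A9 | alternative 3 | 5,7-dimethoxy-2,2,6-trimethylchroman-4-one | COc1cc2OC(C)(C)CC(=O)c2c(OC)c1C
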